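## Retrosynthetic overview

1. Target ⇐ one-pot removal of three allyl groups (allyl carbonate on the lactol, allyl fumarate ester, aryl allyl ether); the lactol centre is fixed just before by acylative dynamic kinetic resolution of the racemic hydroxyphthalide (C–O bond).
2. Depsidone seven-membered ring ⇐ intramolecular dehydrogenative aryl C–O coupling of a depside: the ring A salicylate OH adds to the C–H para to the ring B phenol (key step).
3. Depside ⇐ ester C–O coupling of 4-O-allylhaematommic acid (ring A) with a 5,7-dihydroxy-3-methoxyphthalide that already carries the CH2O–fumarate (ring B).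
4. Ring B ⇐ 3,5-dimethoxybenzaldehyde (bromination, hydroxycarbonylation, demethylation, Mannich, quinone-methide acyloxylation); ring A ⇐ methyl orsellinate; fumarate ⇐ maleic anhydride.
5. Ring order: both benzene rings are bought; the hydroxyphthalide ring is closed first, the dioxepinone (depsidone) ring last.

Assumption: the 3-hydroxyphthalide carbon is the only stereocentre and is labile by ring–chain tautomerism, so it is locked as a carbonate in the penultimate step and unveiled last in a buffered acidic, aprotic medium; the catalyst enantiomer is defined as the one that gives the required sense (to be confirmed by X-ray or ECD).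

## Route

Step 1
Reactants: 1 methyl orsellinate
Product: 2 methyl haematommate
Conditions: Cl2CHOMe (1.2 equiv), TiCl4 (2.2 equiv), CH2Cl2, −10 → 0 °C; then 1 M HCl
Reagents that add atoms: dichloromethyl methyl ether, COC(Cl)Cl (formyl carbon); water, O (formyl oxygen on hydrolysis)
Why: Rieche formylation, in which TiCl4 bound to the 2-phenoxide/ester chelate delivers the electrophile to C-3 (ortho to both hydroxyls) and hydrolysis of the α-chloro ether gives the aldehyde.

Step 2
Reactants: 2 methyl haematommate
Product: 3 methyl 4-(allyloxy)-3-formyl-2-hydroxy-6-methylbenzoate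
Conditions: allyl bromide (1.05 equiv), K2CO3 (1.1 equiv), acetone, 45 °C
Reagents that add atoms: allyl bromide, C=CCBr
Why: Williamson etherification, selective for the 4-OH (one ortho neighbour, para to the ester) over the 2-OH that is flanked and hydrogen-bonded by ester and aldehyde.

Step 3
Reactants: 3 methyl 4-(allyloxy)-3-formyl-2-hydroxy-6-methylbenzoate
Product: 4 4-(allyloxy)-3-formyl-2-hydroxy-6-methylbenzoic acid
Conditions: KOH (5 equiv), DMSO/H2O 4:1, 60 °C; then cold 1 M HCl
Reagents that add atoms: potassium hydroxide, [K+].[OH-]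
Why: Saponification of the hindered salicylate; the aldehyde is deactivated as a vinylogous phenoxide, the allyl ether is inert to hydroxide, and cold acidification avoids decarboxylation.

Step 4
Reactants: 5 3,5-dimethoxybenzaldehyde
Product: 6 2-bromo-3,5-dimethoxybenzaldehyde
Conditions: NBS (1.05 equiv), MeCN, 0 → 20 °C
Reagents that add atoms: N-bromosuccinimide, O=C1CCC(=O)N1Br
Why: Electrophilic aromatic bromination at C-2 (ortho to one methoxy, para to the other), the established regiochemistry for this aldehyde.

Step 5
Reactants: 6 2-bromo-3,5-dimethoxybenzaldehyde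
Product: 7 rac-3-hydroxy-5,7-dimethoxyisobenzofuran-1(3H)-one
Conditions: CO (1 atm), Pd(OAc)2 (3 mol%), Xantphos (4 mol%), K2CO3 (2.5 equiv), 1,4-dioxane/H2O, 90 °C; then 2 M HCl
Reagents that add atoms: carbon monoxide, [C-]#[O+]; water, O
Why: Palladium-catalysed hydroxycarbonylation (oxidative addition, CO insertion, hydrolysis of the acylpalladium); on acidification the 2-formylbenzoic acid closes to the racemic cyclic lactol with the lactone carbonyl on the carbon next to a methoxy group.

Step 6
Reactants: 7 rac-3-hydroxy-5,7-dimethoxyisobenzofuran-1(3H)-one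
Product: 9 rac-5,7-dihydroxy-3-methoxyisobenzofuran-1(3H)-one, via trihydroxyphthalide 8 (not isolated)
Conditions: BBr3 (4 equiv), CH2Cl2, −78 → 20 °C; then MeOH, 0 → 50 °C
Reagents that add atoms: methanol, CO
Why: BBr3 cleavage of both aryl methyl ethers, then Fischer-type pseudo-ester formation at the lactol catalysed by the HBr released on methanol quench (the acetal carbon stays racemic).

Step 7
Reactants: 9 rac-5,7-dihydroxy-3-methoxyisobenzofuran-1(3H)-one
Product: 10 rac-6-[(dimethylamino)methyl]-5,7-dihydroxy-3-methoxyisobenzofuran-1(3H)-one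
Conditions: CH2=NMe2+ I− (1.0 equiv), MeCN, 20 °C; aqueous NaHCO3 work-up
Reagents that add atoms: N,N-dimethylmethyleneiminium iodide (Eschenmoser's salt), C=[N+](C)C.[I-]
Why: Phenolic Mannich reaction with a preformed iminium salt (no free amine to open the pseudo-ester); C-6, between both hydroxyls and favoured by chelation, reacts in preference to C-4.

Step 8
Reactants: 11 maleic anhydride
Product: 13 monoallyl fumarate, via monoallyl maleate 12 (not isolated)
Conditions: allyl alcohol (1.0 equiv), neat, 60 °C; then AlCl3 (3 mol%), 75 °C
Reagents that add atoms: allyl alcohol, C=CCO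
Why: Anhydride alcoholysis gives the Z half-ester, and Lewis-acid-catalysed Z→E isomerisation gives the more stable, crystalline E half-ester (the standard route to monoalkyl fumarates).

Step 9
Reactants: 10 rac-6-[(dimethylamino)methyl]-5,7-dihydroxy-3-methoxyisobenzofuran-1(3H)-one; 13 monoallyl fumarate
Product: 15 allyl (rac-5,7-dihydroxy-3-methoxy-1-oxo-1,3-dihydroisobenzofuran-6-yl)methyl fumarate (ring B fragment), via trimethylammonium iodide 14 (not isolated)
Conditions: MeI (1.05 equiv), MeCN, 20 °C, evaporate; then 13 (3 equiv), NaHCO3 (3 equiv), DMF, 20 → 40 °C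
Reagents that add atoms: iodomethane, CI (its methyl is held only in 14 and leaves as trimethylamine)
Why: N-Methylation turns the amine into a leaving group, base-triggered 1,4-elimination gives the ortho-quinone methide, and the excess fumarate carboxylate adds to its exocyclic carbon (oxa-Michael addition with rearomatisation) to form the benzylic C–O bond.

Step 10
Reactants: 4 4-(allyloxy)-3-formyl-2-hydroxy-6-methylbenzoic acid; 15 ring B fragment
Product: 16 racemic depside: 15 acylated on its 5-OH by the 4-(allyloxy)-3-formyl-2-hydroxy-6-methylbenzoyl group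
Conditions: DCC (1.2 equiv), DMAP (5 mol%), CH2Cl2, 0 → 20 °C
Reagents that add atoms: none
Why: Steglich esterification as in classical depside synthesis; only the non-chelated 5-OH of 15 is acylated, while its chelated 7-OH and the chelated 2-OH of 4 stay free.

Step 11
Reactants: 16 racemic depside
Product: 18 racemic hydroxyphthalide depsidone, via methoxyphthalide depsidone 17 (not isolated)
Conditions: PhI(OCOCF3)2 (1.05 equiv), (CF3)2CHOH, 0.01 M, −20 → 0 °C; then H2O/CF3CO2H, 45 °C
Reagents that add atoms: water, O
Why: Proposed new method: trivalent-iodine-mediated intramolecular dehydrogenative C–H aryloxylation of a depside to a depsidone; the ring B phenol (one ortho acyl group) is oxidised far more easily than the ring A phenol (two ortho acyl groups), so ligand exchange at iodine and loss of PhI give a ring B phenoxenium ion whose ortho positions are blocked and whose only open position, para (C-4 of the phthalide), is where the ester tether holds the ring A 2-OH, so seven-membered C–O closure gives a 4-aryloxycyclohexa-2,5-dienone that tautomerises irreversibly to the diaryl ether; the closest known reaction types are hypervalent-iodine para-functionalisation of phenols by O-nucleophiles and the copper/amine aerobic para C–O coupling of 2,6-disubstituted phenols, neither shown on a salicylate-type depside; the second stage is an ordinary acid hydrolysis of the pseudo-ester acetal.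

Step 12
Reactants: 18 racemic hydroxyphthalide depsidone
Product: 19 (S)-allyl carbonate of the lactol
Conditions: diallyl dicarbonate (1.3 equiv), HyperBTM [cis-3-isopropyl-2-phenyl-3,4-dihydro-2H-benzo[4,5]thiazolo[3,2-a]pyrimidine] (10 mol%, enantiomer chosen for the (S)-carbonate), i-Pr2NEt (10 mol%), toluene, −20 °C
Reagents that add atoms: diallyl dicarbonate, C=CCOC(=O)OC(=O)OCC=C
Why: Acylative dynamic kinetic resolution of a lactol by a chiral isothiourea acyl-transfer catalyst: ring–chain tautomerism racemises 18 while the chiral alkoxycarbonyl-isothiouronium acylates one enantiomer faster, giving a configurationally stable carbonate whose (S) descriptor is the same spatial arrangement as (R) in the target (the carbonate oxygen outranks the ring oxygen).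

Step 13
Reactants: 19 (S)-allyl carbonate of the lactol
Product: 20 target, (R)-lactol
Conditions: Pd(PPh3)4 (5 mol%), HCO2H (4 equiv), pyridine (1 equiv), THF, 0 → 20 °C, dark; cold non-basic isolation
Reagents that add atoms: none
Why: Tsuji–Trost reductive deallylation with formate cleaves only the three O–allyl bonds, and in the acidic buffer the carbonic half-ester loses CO2 as the neutral acid, so the lactol C–O bond is never broken and the (S)-carbonate gives the (R)-lactol with unchanged geometry.

## Compound list

1 | methyl orsellinate (methyl 2,4-dihydroxy-6-methylbenzoate) | COC(=O)c1c(C)cc(O)cc1O | starting material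
2 | methyl haematommate (methyl 3-formyl-2,4-dihydroxy-6-methylbenzoate) | COC(=O)c1c(C)cc(O)c(C=O)c1O | intermediate
3 | methyl 4-(allyloxy)-3-formyl-2-hydroxy-6-methylbenzoate | COC(=O)c1c(C)cc(OCC=C)c(C=O)c1O | intermediate
4 | 4-(allyloxy)-3-formyl-2-hydroxy-6-methylbenzoic acid (ring A acid) | OC(=O)c1c(C)cc(OCC=C)c(C=O)c1O | intermediate
5 | 3,5-dimethoxybenzaldehyde | COc1cc(OC)cc(C=O)c1 | starting material
6 | 2-bromo-3,5-dimethoxybenzaldehyde | COc1cc(OC)c(Br)c(C=O)c1 | intermediate
7 | rac-3-hydroxy-5,7-dimethoxyisobenzofuran-1(3H)-one (cyclic form of 2-formyl-4,6-dimethoxybenzoic acid) | COc1cc(OC)c2C(=O)OC(O)c2c1 | intermediate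
8 | rac-3,5,7-trihydroxyisobenzofuran-1(3H)-one | Oc1cc(O)c2C(=O)OC(O)c2c1 | intermediate
9 | rac-5,7-dihydroxy-3-methoxyisobenzofuran-1(3H)-one | COC1OC(=O)c2c(O)cc(O)cc12 | intermediate
10 | rac-6-[(dimethylamino)methyl]-5,7-dihydroxy-3-methoxyisobenzofuran-1(3H)-one | COC1OC(=O)c2c(O)c(CN(C)C)c(O)cc12 | intermediate
11 | maleic anhydride | O=C1OC(=O)C=C1 | starting material
12 | monoallyl maleate, (Z)-4-(allyloxy)-4-oxobut-2-enoic acid | C=CCOC(=O)/C=C\C(=O)O | intermediate
13 | monoallyl fumarate, (E)-4-(allyloxy)-4-oxobut-2-enoic acid | C=CCOC(=O)/C=C/C(=O)O | intermediate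
14 | rac-[(5,7-dihydroxy-3-methoxy-1-oxo-1,3-dihydroisobenzofuran-6-yl)methyl]trimethylammonium iodide | COC1OC(=O)c2c(O)c(C[N+](C)(C)C)c(O)cc12.[I-] | intermediate
15 | allyl (rac-5,7-dihydroxy-3-methoxy-1-oxo-1,3-dihydroisobenzofuran-6-yl)methyl (E)-but-2-enedioate (ring B fragment) | COC1OC(=O)c2c(O)c(COC(=O)/C=C/C(=O)OCC=C)c(O)cc12 | intermediate
16 | racemic depside: 15 esterified on its 5-OH with acid 4 (free 2-OH on ring A, free 7-OH and C-4–H on ring B) | COC1OC(=O)c2c(O)c(COC(=O)/C=C/C(=O)OCC=C)c(OC(=O)c3c(C)cc(OCC=C)c(C=O)c3O)cc12 | intermediate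
17 | racemic depsidone: 3-allyloxy-4-formyl-8-hydroxy-1-methyl-11-oxo-11H-dibenzo[b,e][1,4]dioxepin with 9-CH2O–(allyl fumarate) and a 6,7-fused 3-methoxyphthalide (acetal carbon on C-6, lactone C=O on C-7) | Cc1cc(OCC=C)c(C=O)c2c1C(=O)Oc1c(COC(=O)/C=C/C(=O)OCC=C)c(O)c3c(c1O2)C(OC)OC3=O | intermediate
18 | racemic hydroxyphthalide depsidone: as 17 with OH in place of OMe on the acetal carbon | Cc1cc(OCC=C)c(C=O)c2c1C(=O)Oc1c(COC(=O)/C=C/C(=O)OCC=C)c(O)c3c(c1O2)C(O)OC3=O | intermediate
19 | (S)-allyl carbonate of 18 (allyloxycarbonyloxy on the acetal carbon; same spatial arrangement as (R) in 20) | Cc1cc(OCC=C)c(C=O)c2c1C(=O)Oc1c(COC(=O)/C=C/C(=O)OCC=C)c(O)c3c(c1O2)[C@H](OC(=O)OCC=C)OC3=O | intermediate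
20 | CNP0379578.1: 4-formyl-3,8-dihydroxy-1-methyl-11-oxo-depsidone with 9-CH2O–(E)-fumaric half-ester and 6,7-fused (R)-3-hydroxyphthalide | Cc1cc(O)c(C=O)c2c1C(=O)Oc1c(COC(=O)/C=C/C(=O)O)c(O)c3c(c1O2)[C@H](O)OC3=O | target

## Step count and risk

Total steps: 13. Longest linear sequence: 9 (steps 4, 5, 6, 7, 9, 10, 11, 12, 13, from 5 to 20).

Three steps most likely to fail:

**Step 9 (quinone-methide acyloxylation).** The quinone methide may instead be captured by phenoxide or water, or the phenol may be O-methylated. The fallback sets out from 9 and comes back at 15. Compound 9 is ortho-formylated at C-6 (MgCl2, Et3N, paraformaldehyde, MeCN, reflux) to rac-6-formyl-5,7-dihydroxy-3-methoxyisobenzofuran-1(3H)-one F1. NaBH4 (THF/MeOH, 0 °C) reduces the aldehyde to rac-5,7-dihydroxy-6-(hydroxymethyl)-3-methoxyisobenzofuran-1(3H)-one F2. A Mitsunobu esterification with 13 (PPh3, DIAD, THF, 0 °C) then gives 15.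

**Step 11 (proposed new oxidative C–O closure).** The chelated ring B phenol may resist oxidation, or the more electron-rich para-aryloxyphenol product may be over-oxidised. The fallback uses known chemistry, sets out from 15 and comes back at 17. Compound 15 is brominated at its only free ring position (NBS, MeCN, −10 °C) to the rac-4-bromo ring B fragment F3. Esterification with 4 under the conditions of step 10 gives the rac-bromo depside F4. An intramolecular Ullmann diaryl ether coupling (CuI 20 mol%, picolinic acid 40 mol%, K3PO4, 1,4-dioxane, 90 °C) closes the depsidone ring to 17, which is hydrolysed as in the second stage of step 11.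

**Step 12 (dynamic kinetic resolution on a crowded, polyfunctional lactol).** Selectivity may be low, the chelated 8-OH may be carbonated, or a non-catalysed racemic pathway may compete. The fallback sets out from 18 and comes back at 20. Compound 18 is deallylated under the conditions of step 13 to the racemic target acid F5. A crystallisation-induced diastereomer transformation with N,N-dimethyl-1-phenylethylamine (the enantiomer that leads to the (R)-lactol; MeCN/EtOAc) follows: the lactol epimerises in solution while the less soluble (R)-lactol ammonium salt F6 crystallises. Partition between cold dilute HCl and EtOAc releases 20.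

Further compounds
F1 | step 9 | rac-6-formyl-5,7-dihydroxy-3-methoxyisobenzofuran-1(3H)-one | COC1OC(=O)c2c(O)c(C=O)c(O)cc12
F2 | step 9 | rac-5,7-dihydroxy-6-(hydroxymethyl)-3-methoxyisobenzofuran-1(3H)-one | COC1OC(=O)c2c(O)c(CO)c(O)cc12
F3 | step 11 | rac-4-bromo ring B fragment (15 with Br at C-4) | COC1OC(=O)c2c(O)c(COC(=O)/C=C/C(=O)OCC=C)c(O)c(Br)c12
F4 | step 11 | rac-bromo depside (16 with Br at C-4 of ring B) | COC1OC(=O)c2c(O)c(COC(=O)/C=C/C(=O)OCC=C)c(OC(=O)c3c(C)cc(OCC=C)c(C=O)c3O)c(Br)c12
F5 | step 12 | racemic target acid (20 without defined lactol configuration) | Cc1cc(O)c(C=O)c2c1C(=O)Oc1c(COC(=O)/C=C/C(=O)O)c(O)c3c(c1O2)C(O)OC3=O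
F6 | step 12 | N,N-dimethyl-1-phenylethylammonium salt of the (R)-lactol acid 20 (the structure does not show the hand of the amine) | Cc1cc(O)c(C=O)c2c1C(=O)Oc1c(COC(=O)/C=C/C(=O)[O-])c(O)c3c(c1O2)[C@H](O)OC3=O.CC([NH+](C)C)c1ccccc1
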